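**Retrosynthetic overview**
1. 15 ⇒ 14: the 2-oxohexyl ketone on ring B stays masked as a hex-1-ynyl group until the last step (alkyne hydration).
2. 14 ⇒ 12: the ring A anhydride and its CH2OH are released together from a cis-dimethyl ester carrying an allylic CH2Br (saponification, then acid).
3. 12 ⇒ 8 + 11: the CH–CH2 bond between the two maleic units and the single (S) stereocentre are made in one metal-free step, an enantioselective γ-alkylation of the ring B anhydride under chiral ammonium ion pairing.
4. 8 ⇒ 1 + 2 + 5 (carbocupration–bromination, Sonogashira coupling, acidolysis); 11 ⇒ 9 (esterification, double allylic bromination).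
5. Ring order: the ring B anhydride is closed first (step 3), the ring A anhydride second (step 7).

Assumption: the sense of induction of the new step 6 is not yet known; the catalyst pseudo-enantiomer used, cinchonidine- or cinchonine-derived, is the one that gives the (S) centre.

Step 1
Reactants: 1 di-tert-butyl but-2-ynedioate; 2 hexylmagnesium bromide
Product: 4 di-tert-butyl (E)-2-bromo-3-hexylbut-2-enedioate (ester groups cis), via vinylcopper adduct 3 (not isolated)
Conditions: CuBr·SMe2 (1.05 equiv), THF, −78 °C; then NBS, −78 to −40 °C; aq. NH4Cl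
Reagents that add atoms: N-bromosuccinimide O=C1CCC(=O)N1Br
Why: The hexylcopper reagent adds syn across the acetylenic diester (carbocupration, a conjugate addition) and NBS brominates the resulting vinylcopper with retention, so the two esters end up cis as ring B needs.

Step 2
Reactants: 4 di-tert-butyl (E)-2-bromo-3-hexylbut-2-enedioate; 5 hex-1-yne
Product: 6 di-tert-butyl (Z)-2-hexyl-3-(hex-1-yn-1-yl)but-2-enedioate
Conditions: Pd(PPh3)2Cl2 (3 mol%), CuI (6 mol%), Et3N, THF, 50 °C
Reagents that add atoms: none
Why: Sonogashira coupling of the electron-poor vinyl bromide keeps the alkene geometry and installs the hex-1-ynyl group, a masked 2-oxohexyl chain with no acidic hydrogen next to the ring.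

Step 3
Reactants: 6 di-tert-butyl (Z)-2-hexyl-3-(hex-1-yn-1-yl)but-2-enedioate
Product: 8 3-hexyl-4-(hex-1-yn-1-yl)furan-2,5-dione, via cis-diacid 7 (not isolated)
Conditions: TFA/CH2Cl2 1:1, rt; then toluene, 60 °C, evaporation
Reagents that add atoms: none
Why: Acidolysis of the two tert-butyl esters gives the cis-diacid, which, like other 2,3-disubstituted maleic acids, loses water on concentration and closes ring B as the anhydride (cyclodehydration).

Step 4
Reactants: 9 3,4-dimethylfuran-2,5-dione
Product: 10 dimethyl (Z)-2,3-dimethylbut-2-enedioate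
Conditions: MeOH, H2SO4 (cat.), reflux, 3 Å sieves (Soxhlet)
Reagents that add atoms: methanol CO
Why: Fischer esterification with removal of water opens the anhydride to the diester, and the cis geometry is inherited from the ring.

Step 5
Reactants: 10 dimethyl (Z)-2,3-dimethylbut-2-enedioate
Product: 11 dimethyl (Z)-2,3-bis(bromomethyl)but-2-enedioate
Conditions: NBS (2.1 equiv), AIBN (5 mol%), PhCF3, 85 °C
Reagents that add atoms: N-bromosuccinimide O=C1CCC(=O)N1Br
Why: Wohl–Ziegler radical bromination takes one hydrogen from each of the two equivalent allylic methyl groups, while the electron-poor tetrasubstituted alkene does not add bromine radicals and so keeps its cis geometry.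

Step 6
Reactants: 8 3-hexyl-4-(hex-1-yn-1-yl)furan-2,5-dione; 11 dimethyl (Z)-2,3-bis(bromomethyl)but-2-enedioate
Product: 12 dimethyl (E)-2-(bromomethyl)-3-[(2S)-2-[4-(hex-1-yn-1-yl)-2,5-dioxo-2,5-dihydrofuran-3-yl]heptyl]but-2-enedioate (ester groups cis)
Conditions: 11 (3 equiv), N-(9-anthracenylmethyl)cinchonidinium or -cinchoninium chloride (10 mol%, one pseudo-enantiomer, chosen for the required face), Cs2CO3 (1.5 equiv, powdered), toluene/CH2Cl2 4:1, 4 Å sieves, −40 °C
Reagents that add atoms: none
Why: Proposed new method: an ion-pair-catalysed, γ-selective enantioselective alkylation of a maleic anhydride dienolate, in which Cs2CO3 removes a hydrogen from the ring-bound CH2 of the hexyl group of 8 (the most acidic C–H, since the alkyne leaves no C–H next to the ring and the remote propargylic CH2 would need a strained cumulenolate), the chiral cinchona ammonium cation pairs with the dienolate oxygen and shields one face of the exocyclic carbon, the fully substituted alkynyl-bearing α-carbon is blocked so that SN2 attack on an allylic bromide of 11 occurs at the γ-carbon and restores the maleic anhydride while setting the (S) centre, the cis geometry of both units is kept by the anhydride ring and by direct SN2 substitution, and the far less acidic acyclic diester 11 is not deprotonated by the weak base; the closest known reaction types are asymmetric phase-transfer alkylation of enolates with allylic bromides and organocatalytic vinylogous allylic alkylation of butenolides, and the γ-nucleophilicity of alkylmaleic anhydride anions is the one seen in biomimetic nonadride dimerisations.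

Step 7
Reactants: 12 dimethyl (E)-2-(bromomethyl)-3-[(2S)-2-[4-(hex-1-yn-1-yl)-2,5-dioxo-2,5-dihydrofuran-3-yl]heptyl]but-2-enedioate
Product: 14 3-[(2S)-2-[4-(hex-1-yn-1-yl)-2,5-dioxo-2,5-dihydrofuran-3-yl]heptyl]-4-(hydroxymethyl)furan-2,5-dione, via tetra-acid 13 (not isolated)
Conditions: LiOH·H2O (8 equiv), THF/H2O 3:1 (no alcohol cosolvent), 0 °C to rt; then 2 M HCl to pH 1; toluene azeotrope
Reagents that add atoms: lithium hydroxide [Li+].[OH-]; water O
Why: Hydroxide opens the ring B anhydride at once to its dicarboxylate (which removes the acidity of the stereocentre), saponifies the two methyl esters and displaces the allylic bromide (ester hydrolysis plus SN2), and acidification lets both cis-diacids cyclodehydrate to anhydrides while the CH2OH, held trans to the only carboxyl it could lactonise with, stays free.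

Step 8
Reactants: 14 3-[(2S)-2-[4-(hex-1-yn-1-yl)-2,5-dioxo-2,5-dihydrofuran-3-yl]heptyl]-4-(hydroxymethyl)furan-2,5-dione
Product: 15 3-(hydroxymethyl)-4-[(2S)-2-[2,5-dioxo-4-(2-oxohexyl)-2,5-dihydrofuran-3-yl]heptyl]furan-2,5-dione
Conditions: Ph3PAuNTf2 (5 mol%), H2O (5 equiv), 1,4-dioxane, 60 °C; toluene azeotrope
Reagents that add atoms: water O
Why: Gold-catalysed alkyne hydration adds water at the butyl-bearing alkyne carbon (the δ-position of the ene-dione and the carbon that best carries positive charge), and tautomerisation of the enol gives the ring–CH2–C(=O)–Bu ketone under neutral conditions that leave the stereocentre untouched.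

**Compound list**
1 | di-tert-butyl but-2-ynedioate (di-tert-butyl acetylenedicarboxylate) | CC(C)(C)OC(=O)C#CC(=O)OC(C)(C)C | starting material
2 | hexylmagnesium bromide | CCCCCC[Mg]Br | starting material
3 | vinylcopper adduct: di-tert-butyl 2-cuprio-3-hexylbut-2-enedioate, hexyl and copper cis | CCCCCC/C(C(=O)OC(C)(C)C)=C(\[Cu])C(=O)OC(C)(C)C | intermediate
4 | di-tert-butyl (E)-2-bromo-3-hexylbut-2-enedioate (ester groups cis) | CCCCCC/C(C(=O)OC(C)(C)C)=C(\Br)C(=O)OC(C)(C)C | intermediate
5 | hex-1-yne | CCCCC#C | starting material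
6 | di-tert-butyl (Z)-2-hexyl-3-(hex-1-yn-1-yl)but-2-enedioate | CCCCCC/C(C(=O)OC(C)(C)C)=C(\C#CCCCC)C(=O)OC(C)(C)C | intermediate
7 | cis-diacid: (Z)-2-hexyl-3-(hex-1-yn-1-yl)but-2-enedioic acid | CCCCCC/C(C(=O)O)=C(\C#CCCCC)C(=O)O | intermediate
8 | 3-hexyl-4-(hex-1-yn-1-yl)furan-2,5-dione (ring B anhydride) | CCCCCCC1=C(C#CCCCC)C(=O)OC1=O | intermediate
9 | 3,4-dimethylfuran-2,5-dione (2,3-dimethylmaleic anhydride) | CC1=C(C)C(=O)OC1=O | starting material
10 | dimethyl (Z)-2,3-dimethylbut-2-enedioate | COC(=O)/C(C)=C(/C)C(=O)OC | intermediate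
11 | dimethyl (Z)-2,3-bis(bromomethyl)but-2-enedioate | COC(=O)/C(CBr)=C(/CBr)C(=O)OC | intermediate
12 | dimethyl (E)-2-(bromomethyl)-3-[(2S)-2-[4-(hex-1-yn-1-yl)-2,5-dioxo-2,5-dihydrofuran-3-yl]heptyl]but-2-enedioate (ester groups cis) | CCCCC[C@@H](C/C(C(=O)OC)=C(\CBr)C(=O)OC)C1=C(C#CCCCC)C(=O)OC1=O | intermediate
13 | tetra-acid: (Z)-2-(hydroxymethyl)-3-[(2S)-2-[(1Z)-1,2-dicarboxyoct-1-en-3-yn-1-yl]heptyl]but-2-enedioic acid (both rings open) | CCCCC[C@@H](C/C(C(=O)O)=C(\CO)C(=O)O)/C(C(=O)O)=C(\C#CCCCC)C(=O)O | intermediate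
14 | 3-[(2S)-2-[4-(hex-1-yn-1-yl)-2,5-dioxo-2,5-dihydrofuran-3-yl]heptyl]-4-(hydroxymethyl)furan-2,5-dione | CCCCC[C@@H](CC1=C(CO)C(=O)OC1=O)C1=C(C#CCCCC)C(=O)OC1=O | intermediate
15 | 3-(hydroxymethyl)-4-[(2S)-2-[2,5-dioxo-4-(2-oxohexyl)-2,5-dihydrofuran-3-yl]heptyl]furan-2,5-dione (CNP0537712.1) | CCCCC[C@@H](CC1=C(CO)C(=O)OC1=O)C1=C(CC(=O)CCCC)C(=O)OC1=O | target

**Step count and risks**
Total step count: 8 (steps 1–3 give 8, steps 4–5 give 11, steps 6–8 join them and finish). Longest linear sequence: 6 steps (1, 2, 3, 6, 7, 8).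

Step 6 (the proposed new step) is the most likely to fail. The dienolate may alkylate at the α-carbon or at oxygen, the enantiomeric excess may be low, the base may isomerise the alkyne to an allene, or it may open the anhydride. The fallback uses known auxiliary chemistry in place of the ion-pair alkylation and builds ring B afterwards; it sets out from 11 and comes back to the route at 15. Heptanal and (S)-1-amino-2-(methoxymethyl)pyrrolidine are condensed to the SAMP hydrazone of heptanal F1. Its lithium azaenolate (LiN(iPr)2, THF, 0 °C) is alkylated with 11 (3 equiv, −100 °C) in an Enders alkylation to give the bromomethyl hydrazone F2 with the (S) centre. KOAc in DMF exchanges the remaining bromide for acetate to give the acetoxymethyl hydrazone F3. Ozonolysis (O3, CH2Cl2, −78 °C, then Me2S) releases the (S)-aldehyde F4. Ohira–Bestmann homologation (dimethyl (1-diazo-2-oxopropyl)phosphonate, K2CO3, MeOH, 0 °C, which also methanolyses the acetate) gives the terminal alkyne F5. CuI-catalysed coupling with 1-diazohexan-2-one gives the β,γ-alkynyl ketone F6. Nickel-catalysed double carboxylation with CO2 (Ni(acac)2, 2,2'-bipyridine, Zn, MgBr2, DMF, rt) closes ring B to the keto anhydride F7. Me3SnOH (1,2-dichloroethane, 80 °C) and then 1 M HCl cleave the methyl esters and close ring A to give 15.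

Step 8 may give the wrong regiochemistry (a hexanoyl group) or stall in the presence of the free alcohol and the anhydrides. The fallback replaces electrophilic hydration by a radical addition whose regiochemistry is fixed by the conjugated vinyl radical; it sets out from 14 and comes back at 15. Thiol–yne addition of benzenethiol (PhSH, AIBN, benzene, 80 °C) places sulfur on the butyl-bearing carbon and gives the vinyl sulfide F8 (E/Z mixture). Hydrolysis of this vinylogous thioester (TFA/H2O 9:1, 50 °C) gives 15.

Step 5 may over-brominate or lose the cis geometry through reversible bromine-radical addition to the acyclic diester. The fallback brominates while the ring still locks the geometry; it sets out from 9 and comes back at 11. Bromination of 9 (NBS 2.2 equiv, AIBN, PhCF3, reflux) gives 3,4-bis(bromomethyl)furan-2,5-dione F9. Methanol opens it to the half ester F10, which is esterified at once with Me3SiCHN2 (toluene/MeOH, 0 °C) to give 11.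

**Further compounds**
F1 | step 6 | SAMP hydrazone of heptanal: (S,E)-N-heptylidene-2-(methoxymethyl)pyrrolidin-1-amine | CCCCCC/C=N/N1CCC[C@H]1COC
F2 | step 6 | bromomethyl hydrazone: SAMP hydrazone of (S)-2-pentyl-3-[ring A dimethyl ester with CH2Br]propanal | CCCCC[C@@H](C/C(C(=O)OC)=C(\CBr)C(=O)OC)/C=N/N1CCC[C@H]1COC
F3 | step 6 | acetoxymethyl hydrazone: as F2 with CH2OAc in place of CH2Br | CCCCC[C@@H](C/C(C(=O)OC)=C(\COC(C)=O)C(=O)OC)/C=N/N1CCC[C@H]1COC
F4 | step 6 | (S)-aldehyde: dimethyl (Z)-2-(acetoxymethyl)-3-[(2S)-2-formylheptyl]but-2-enedioate | CCCCC[C@@H](C/C(C(=O)OC)=C(\COC(C)=O)C(=O)OC)C=O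
F5 | step 6 | terminal alkyne: dimethyl (Z)-2-[(2S)-2-ethynylheptyl]-3-(hydroxymethyl)but-2-enedioate | CCCCC[C@@H](C/C(C(=O)OC)=C(\CO)C(=O)OC)C#C
F6 | step 6 | β,γ-alkynyl ketone: dimethyl (Z)-2-(hydroxymethyl)-3-[(2S)-6-oxo-2-pentyldec-3-yn-1-yl]but-2-enedioate | CCCCC[C@@H](C/C(C(=O)OC)=C(\CO)C(=O)OC)C#CCC(=O)CCCC
F7 | step 6 | keto anhydride: dimethyl (Z)-2-(hydroxymethyl)-3-[(2S)-2-[2,5-dioxo-4-(2-oxohexyl)-2,5-dihydrofuran-3-yl]heptyl]but-2-enedioate | CCCCC[C@@H](C/C(C(=O)OC)=C(\CO)C(=O)OC)C1=C(CC(=O)CCCC)C(=O)OC1=O
F8 | step 8 | vinyl sulfide: 3-(hydroxymethyl)-4-[(2S)-2-[2,5-dioxo-4-[2-(phenylsulfanyl)hex-1-en-1-yl]-2,5-dihydrofuran-3-yl]heptyl]furan-2,5-dione | CCCCC[C@@H](CC1=C(CO)C(=O)OC1=O)C1=C(C=C(CCCC)Sc2ccccc2)C(=O)OC1=O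
F9 | step 5 | 3,4-bis(bromomethyl)furan-2,5-dione | BrCC1=C(CBr)C(=O)OC1=O
F10 | step 5 | half ester: (Z)-2,3-bis(bromomethyl)-4-methoxy-4-oxobut-2-enoic acid | COC(=O)/C(CBr)=C(/CBr)C(=O)O
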